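**Assumption:** (1R,4R)-p-mentha-2,8-dien-1-ol (hydroxyl anti to isopropenyl; made on scale from (R)-(+)-limonene) is taken as purchasable; C1–C15 in the explanations follow kalihinane numbering (ring A C1–C6 with C4=C5, ring B C1/C6–C10, oxane C11–C15). Nothing here has been run; selectivities are predictions.

## Retrosynthetic overview

1. C7–H is set last by formamide-directed hydrogenation of a C7=C8 alkene; C10–N comes before it by Markovnikov hydroazidation of a C10 exocyclic methylene, then azide → formamide.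
2. Ring B (C8–C9 and C6–C7) is closed in one electroreductive nickel-catalysed [4+2] annulation of a terminal alkyne (oxane fragment) with a 1,4-bis-allylic electrophile (ring A fragment).
3. Oxane fragment: (R)-linalool → chloroetherification (C11 bought, C14 set from C11) → ozonolysis → Ohira–Bestmann alkyne.
4. Ring A fragment: (1R,4R)-p-mentha-2,8-dien-1-ol (C1 bought) → tertiary allylic carbonate → ene-chlorination of the isopropenyl group.
5. Ring order: oxane ring first, ring A bought, ring B last; C6, C10 and C7 are then set in that order under substrate control.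

## Route

Step 1
Reactants: 1 (R)-(−)-linalool [(3R)-3,7-dimethylocta-1,6-dien-3-ol]
Product: 2 (3S,6R)-3-chloro-6-ethenyl-2,2,6-trimethyloxane
Conditions: NCS (1.1 equiv), Ph3P=S (5 mol%), CH2Cl2, −20 → 0 °C; chromatographic removal of the 3-epimer
Reagents that add atoms: N-chlorosuccinimide, O=C1CCC(=O)N1Cl
Why: Chloronium-induced 6-endo (Markovnikov) chloroetherification of the trisubstituted alkene by the tertiary hydroxyl leaves the vinyl group untouched and sets C14 relative to the bought C11 through a chair transition state with equatorial chlorine, but with little preference (expect about 1:1), so the isomer with chlorine trans to vinyl is isolated by separation.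

Step 2
Reactants: 2 (3S,6R)-3-chloro-6-ethenyl-2,2,6-trimethyloxane
Product: 3 (2R,5S)-5-chloro-2,6,6-trimethyloxane-2-carbaldehyde
Conditions: O3, CH2Cl2, −78 °C; then Me2S, −78 → 25 °C
Reagents that add atoms: ozone, [O-][O+]=O
Why: Ozonolysis with reductive work-up cleaves the only alkene, and the aldehyde has a quaternary α-carbon so nothing can epimerise.

Step 3
Reactants: 3 (2R,5S)-5-chloro-2,6,6-trimethyloxane-2-carbaldehyde
Product: 4 (3S,6R)-3-chloro-6-ethynyl-2,2,6-trimethyloxane
Conditions: dimethyl (1-diazo-2-oxopropyl)phosphonate, K2CO3, MeOH, 0 → 25 °C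
Reagents that add atoms: dimethyl (1-diazo-2-oxopropyl)phosphonate, COP(=O)(OC)C(=[N+]=[N-])C(C)=O
Why: Ohira–Bestmann (Seyferth–Gilbert) homologation works on non-enolisable hindered aldehydes under mild base that leaves the secondary chloride alone; no stereocentre is touched.

Step 4
Reactants: 5 (1R,4R)-1-methyl-4-(prop-1-en-2-yl)cyclohex-2-en-1-ol
Product: 7 methyl (1R,4R)-1-methyl-4-(prop-1-en-2-yl)cyclohex-2-en-1-yl carbonate, via lithium alkoxide 6 (not isolated)
Conditions: n-BuLi, THF, −78 °C; then ClCO2Me, −78 → 0 °C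
Reagents that add atoms: methyl chloroformate, COC(Cl)=O
Why: O-acylation of the lithium alkoxide is the standard way to make tertiary allylic carbonates and touches no stereocentre.

Step 5
Reactants: 7 methyl (1R,4R)-1-methyl-4-(prop-1-en-2-yl)cyclohex-2-en-1-yl carbonate
Product: 8 methyl (1R,4R)-4-(3-chloroprop-1-en-2-yl)-1-methylcyclohex-2-en-1-yl carbonate
Conditions: Ca(OCl)2, CO2 (dry ice), CH2Cl2/H2O, 0 °C
Reagents that add atoms: calcium hypochlorite, [Ca+2].[O-]Cl.[O-]Cl
Why: Ene-type allylic chlorination by hypochlorous acid (Wolinsky conditions) picks the electron-richer 1,1-disubstituted isopropenyl group over the ring alkene, which is deactivated by the allylic carbonate; no stereocentre changes.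

Step 6
Reactants: 4 (3S,6R)-3-chloro-6-ethynyl-2,2,6-trimethyloxane, 8 methyl (1R,4R)-4-(3-chloroprop-1-en-2-yl)-1-methylcyclohex-2-en-1-yl carbonate
Product: 9 (3S,6R)-3-chloro-2,2,6-trimethyl-6-[(4aR,8aS)-7-methyl-4-methylidene-3,4,4a,5,6,8a-hexahydronaphthalen-1-yl]oxane
Conditions: NiBr2(MeOCH2CH2OMe) (10 mol%), 4,4′-di-tert-butyl-2,2′-bipyridine (12 mol%), LiBr, DMA, undivided cell, Zn anode, Ni-foam cathode, 5 mA (about 2.3 F/mol), 25 °C; 8 added over 4 h
Reagents that add atoms: none
Why: Proposed new method: an electroreductive nickel-catalysed [4+2] annulation of a 1,4-bis-allylic electrophile with a terminal alkyne, in which cathodically formed zerovalent nickel inserts first into the primary allylic C–Cl bond of 8, the allylnickel adds syn across the alkyne of 4 with the allyl group going to the CH terminus and nickel to the carbon bearing the bulky oxanyl group (C8–C9), and the tethered alkenylnickel, after further reduction, adds oxidatively to the tertiary allylic carbonate anti to the leaving group and reductively eliminates at the secondary allyl terminus (C6–C7, six-membered ring), so the new bond lies on the tether face, cis to the bought C1, and C6 is set by the carbonate configuration; the closest known reaction types are Chiusoli-type allylnickelation of alkynes and nickel-catalysed (electro)reductive alkenyl–allyl cross-electrophile coupling.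

Step 7
Reactants: 9 (3S,6R)-3-chloro-2,2,6-trimethyl-6-[(4aR,8aS)-7-methyl-4-methylidene-3,4,4a,5,6,8a-hexahydronaphthalen-1-yl]oxane
Product: 10 (3S,6R)-6-[(4R,4aR,8aS)-4-azido-4,7-dimethyl-3,4,4a,5,6,8a-hexahydronaphthalen-1-yl]-3-chloro-2,2,6-trimethyloxane
Conditions: Co(BF4)2·6H2O (6 mol%), achiral salicylaldimine ligand (potassium 2-[(3,5-di-tert-butyl-2-hydroxybenzylidene)amino]-2,2-diphenylacetate), TsN3, PhSiH3, t-BuOOH (cat.), EtOH, 25 °C
Reagents that add atoms: 4-methylbenzenesulfonyl azide, Cc1ccc(cc1)S(=O)(=O)N=[N+]=[N-]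
Why: Mukaiyama-type hydrogen-atom-transfer hydroazidation puts H on the terminal carbon of the 1,1-disubstituted alkene faster than on either trisubstituted alkene, and the tertiary C10 radical takes azide on the convex face of the cis-fused bicycle, anti to the ring A carbon on C1, which sets C10 with nitrogen cis to H1.

Step 8
Reactants: 10 (3S,6R)-6-[(4R,4aR,8aS)-4-azido-4,7-dimethyl-3,4,4a,5,6,8a-hexahydronaphthalen-1-yl]-3-chloro-2,2,6-trimethyloxane
Product: 13 N-[(1R,4aS,8aR)-4-[(2R,5S)-5-chloro-2,6,6-trimethyloxan-2-yl]-1,6-dimethyl-1,2,4a,7,8,8a-hexahydronaphthalen-1-yl]formamide, via iminophosphorane 11 (not isolated), via amine 12 (not isolated)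
Conditions: PMe3, THF, 25 °C; H2O, 50 °C; then acetic formic anhydride, Et3N, 0 → 25 °C
Reagents that add atoms: acetic formic anhydride, CC(=O)OC=O
Why: Staudinger reduction followed by N-formylation with the mixed anhydride converts the hindered tertiary azide to the formamide without touching any stereocentre or alkene.

Step 9
Reactants: 13 N-[(1R,4aS,8aR)-4-[(2R,5S)-5-chloro-2,6,6-trimethyloxan-2-yl]-1,6-dimethyl-1,2,4a,7,8,8a-hexahydronaphthalen-1-yl]formamide
Product: 14 N-[(1R,4R,4aS,8aR)-4-[(2R,5S)-5-chloro-2,6,6-trimethyloxan-2-yl]-1,6-dimethyl-1,2,3,4,4a,7,8,8a-octahydronaphthalen-1-yl]formamide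
Conditions: [Rh(C7H8)(Ph2P(CH2)4PPh2)]BF4 (10 mol%), H2 (55 bar), CH2Cl2, 25 °C; stopped after 1 equiv H2
Reagents that add atoms: none
Why: Amide-directed homogeneous hydrogenation, in which the cationic rhodium bound to the formamide carbonyl on the convex face delivers H2 to the nearby C7=C8 bond from that face (H7 cis to H6 and to nitrogen, setting C7), while the undirected trisubstituted ring A alkene reacts much more slowly with this catalyst.

## Compound list

1 | (R)-(−)-linalool, (3R)-3,7-dimethylocta-1,6-dien-3-ol | C=C[C@](C)(O)CCC=C(C)C | starting material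
2 | (3S,6R)-3-chloro-6-ethenyl-2,2,6-trimethyloxane (chlorine trans to vinyl) | C=C[C@@]1(C)CC[C@H](Cl)C(C)(C)O1 | intermediate
3 | (2R,5S)-5-chloro-2,6,6-trimethyloxane-2-carbaldehyde | O=C[C@@]1(C)CC[C@H](Cl)C(C)(C)O1 | intermediate
4 | (3S,6R)-3-chloro-6-ethynyl-2,2,6-trimethyloxane | C#C[C@@]1(C)CC[C@H](Cl)C(C)(C)O1 | intermediate
5 | (1R,4R)-1-methyl-4-(prop-1-en-2-yl)cyclohex-2-en-1-ol (hydroxyl anti to isopropenyl) | C[C@]1(O)C=C[C@@H](CC1)C(C)=C | starting material
6 | lithium (1R,4R)-1-methyl-4-(prop-1-en-2-yl)cyclohex-2-en-1-olate (lithium alkoxide) | C[C@]1([O-])C=C[C@@H](CC1)C(C)=C.[Li+] | intermediate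
7 | methyl (1R,4R)-1-methyl-4-(prop-1-en-2-yl)cyclohex-2-en-1-yl carbonate | C[C@]1(OC(=O)OC)C=C[C@@H](CC1)C(C)=C | intermediate
8 | methyl (1R,4R)-4-(3-chloroprop-1-en-2-yl)-1-methylcyclohex-2-en-1-yl carbonate | C[C@]1(OC(=O)OC)C=C[C@@H](CC1)C(CCl)=C | intermediate
9 | (3S,6R)-3-chloro-2,2,6-trimethyl-6-[(4aR,8aS)-7-methyl-4-methylidene-3,4,4a,5,6,8a-hexahydronaphthalen-1-yl]oxane (cis-fused triene) | CC1=C[C@H]2[C@@H](CC1)C(=C)CC=C2[C@@]1(C)CC[C@H](Cl)C(C)(C)O1 | intermediate
10 | (3S,6R)-6-[(4R,4aR,8aS)-4-azido-4,7-dimethyl-3,4,4a,5,6,8a-hexahydronaphthalen-1-yl]-3-chloro-2,2,6-trimethyloxane | CC1=C[C@H]2[C@@H](CC1)[C@](C)(N=[N+]=[N-])CC=C2[C@@]1(C)CC[C@H](Cl)C(C)(C)O1 | intermediate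
11 | iminophosphorane, P,P,P-trimethyl-N-[(1R,4aS,8aR)-4-[(2R,5S)-5-chloro-2,6,6-trimethyloxan-2-yl]-1,6-dimethyl-1,2,4a,7,8,8a-hexahydronaphthalen-1-yl]phosphine imide | CC1=C[C@H]2[C@@H](CC1)[C@](C)(N=P(C)(C)C)CC=C2[C@@]1(C)CC[C@H](Cl)C(C)(C)O1 | intermediate
12 | (1R,4aS,8aR)-4-[(2R,5S)-5-chloro-2,6,6-trimethyloxan-2-yl]-1,6-dimethyl-1,2,4a,7,8,8a-hexahydronaphthalen-1-amine | CC1=C[C@H]2[C@@H](CC1)[C@](C)(N)CC=C2[C@@]1(C)CC[C@H](Cl)C(C)(C)O1 | intermediate
13 | N-[(1R,4aS,8aR)-4-[(2R,5S)-5-chloro-2,6,6-trimethyloxan-2-yl]-1,6-dimethyl-1,2,4a,7,8,8a-hexahydronaphthalen-1-yl]formamide | CC1=C[C@H]2[C@@H](CC1)[C@](C)(NC=O)CC=C2[C@@]1(C)CC[C@H](Cl)C(C)(C)O1 | intermediate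
14 | N-[(1R,4R,4aS,8aR)-4-[(2R,5S)-5-chloro-2,6,6-trimethyloxan-2-yl]-1,6-dimethyl-1,2,3,4,4a,7,8,8a-octahydronaphthalen-1-yl]formamide | CC1=C[C@H]2[C@@H](CC1)[C@](C)(NC=O)CC[C@H]2[C@@]1(C)CC[C@H](Cl)C(C)(C)O1 | target

## Step count and risks

Total steps: 9. Longest linear sequence: 7 (steps 1, 2, 3, 6, 7, 8, 9 from linalool; the ring A branch is steps 4 and 5).

**Most likely to fail, first: step 6 (the proposed annulation).** Likely failure modes are allyl–allyl homocoupling, loss of the doubly allylic C1 hydrogen from the allylnickel to give dienes, reversed alkyne insertion, and early ionisation of the tertiary carbonate. The fallback uses known stepwise chemistry, sets out from 2 and 8 and returns at 9. Tsuji–Wacker oxidation of 2 (PdCl2, CuCl, O2, DMF/H2O) gives the methyl ketone 1-[(2R,5S)-5-chloro-2,6,6-trimethyloxan-2-yl]ethan-1-one F1. Its lithium enolate (LiN(iPr)2, THF, −78 °C; only one side can enolise) is alkylated by the allylic chloride 8 (NaI) to the keto carbonate methyl (1R,4R)-4-{5-[(2R,5S)-5-chloro-2,6,6-trimethyloxan-2-yl]-5-oxopent-1-en-2-yl}-1-methylcyclohex-2-en-1-yl carbonate F2. Trapping the Z enolate (KN(SiMe3)2, PhNTf2) gives the enol triflate methyl (1R,4R)-4-[(4Z)-5-[(2R,5S)-5-chloro-2,6,6-trimethyloxan-2-yl]-5-(trifluoromethanesulfonyloxy)penta-1,4-dien-2-yl]-1-methylcyclohex-2-en-1-yl carbonate F3. An intramolecular nickel-catalysed reductive alkenyl–allyl cross-electrophile coupling (NiBr2(MeOCH2CH2OMe), 2,2′-bipyridine, Zn powder, DMA) then closes ring B to 9.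

**Second: step 9 (directed hydrogenation).** The hindered C7=C8 bond may react too slowly, the ring A alkene may be reduced as well, or the skipped diene may isomerise. The fallback masks the competing alkene, sets out from 13 and returns at 14. Dimethyldioxirane (acetone, −20 °C) epoxidises the more accessible ring A alkene from the convex face to give the 4α,5α-epoxide of formamide 13 F5. With no other alkene left, [Ir(C8H12)(PCy3)(C5H5N)]PF6/H2 (CH2Cl2) saturates C7=C8 from the formamide face to give the 4α,5α-epoxide of target 14 F6. CH3ReO3 (cat.)/PPh3 deoxygenation restores the C4=C5 alkene and gives 14.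

**Third: step 7 (hydroazidation).** Face selectivity at C10 is a prediction, and hydrogen-atom transfer to the trisubstituted alkenes or isomerisation of the skipped triene could compete. The fallback is an ionic rather than radical Markovnikov azidation, sets out from 9 and returns at 10. Azidomercuration of the least hindered 1,1-disubstituted alkene (Hg(OAc)2, NaN3, THF/H2O) gives the organomercurial {[(1R,4aS,8aR)-1-azido-4-[(2R,5S)-5-chloro-2,6,6-trimethyloxan-2-yl]-6-methyl-1,2,4a,7,8,8a-hexahydronaphthalen-1-yl]methyl}mercury acetate F4, with azide entering the tertiary carbon from the open convex face. NaBH4/NaOH demercuration gives 10.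

## Further compounds

F1 | step 6 | 1-[(2R,5S)-5-chloro-2,6,6-trimethyloxan-2-yl]ethan-1-one | CC(=O)[C@@]1(C)CC[C@H](Cl)C(C)(C)O1
F2 | step 6 | methyl (1R,4R)-4-{5-[(2R,5S)-5-chloro-2,6,6-trimethyloxan-2-yl]-5-oxopent-1-en-2-yl}-1-methylcyclohex-2-en-1-yl carbonate | C[C@]1(OC(=O)OC)C=C[C@@H](CC1)C(=C)CCC(=O)[C@@]1(C)CC[C@H](Cl)C(C)(C)O1
F3 | step 6 | methyl (1R,4R)-4-[(4Z)-5-[(2R,5S)-5-chloro-2,6,6-trimethyloxan-2-yl]-5-(trifluoromethanesulfonyloxy)penta-1,4-dien-2-yl]-1-methylcyclohex-2-en-1-yl carbonate | C[C@]1(OC(=O)OC)C=C[C@@H](CC1)C(=C)C/C=C(\OS(=O)(=O)C(F)(F)F)[C@@]1(C)CC[C@H](Cl)C(C)(C)O1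
F4 | step 7 | {[(1R,4aS,8aR)-1-azido-4-[(2R,5S)-5-chloro-2,6,6-trimethyloxan-2-yl]-6-methyl-1,2,4a,7,8,8a-hexahydronaphthalen-1-yl]methyl}mercury acetate | CC1=C[C@H]2[C@@H](CC1)[C@](C[Hg]OC(C)=O)(N=[N+]=[N-])CC=C2[C@@]1(C)CC[C@H](Cl)C(C)(C)O1
F5 | step 9 | 4α,5α-epoxide of formamide 13 (oxirane on ring A, oxygen on the face of the ring-fusion hydrogens) | C[C@@]13O[C@H]3[C@H]2[C@@H](CC1)[C@](C)(NC=O)CC=C2[C@@]1(C)CC[C@H](Cl)C(C)(C)O1
F6 | step 9 | 4α,5α-epoxide of target 14 (oxirane on ring A, oxygen on the face of the ring-fusion hydrogens) | C[C@@]13O[C@H]3[C@H]2[C@@H](CC1)[C@](C)(NC=O)CC[C@H]2[C@@]1(C)CC[C@H](Cl)C(C)(C)O1
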